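The dihydropyran (ring B) is cut at C2–C3 and C4–C4a. This releases C3–C4 as a two-carbon unit and leaves an aryl ether of the side-chain methyl ketone. The key step exploits the C4a=C8a–O1–C2 array: O1 stabilises a cation at C2 (O-aryl oxocarbenium ion), while O1 and O7 make C4a of ring A nucleophilic. A silyl vinyl ether is stitched between these two carbons in an enantioselective formal [4+2] (oxa-Povarov) annulation under a confined chiral acid, closing ring B and setting C2 at once. The precursor is an acyclic orcinol enol ether that already carries the complete (2Z,6E)-dienoate chain. The C4 oxygen left behind is removed by ionic reduction.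

Key step: step 6

Assumption: geranylacetone is used as the pure E isomer, and the trifluoroethyl phosphonopropanoate and the silyl vinyl ether are taken as catalogue reagents; chromane numbering (O1, C2–C4, C4a, C5–C8, C8a) is used, ring A is the arene, ring B the dihydropyran, and side-chain carbons are counted from C2 as C1', C2' and so on.

Step 1
Reactants: 1 orcinol (5-methylbenzene-1,3-diol, anhydrous, 2.5 equiv)
Product: 2 3-methyl-5-(triisopropylsilyloxy)phenol
Conditions: i-Pr3SiCl (1.0 equiv), imidazole, DMF, 0 °C to rt
Reagents that add atoms: triisopropylsilyl chloride, CC(C)[Si](Cl)(C(C)C)C(C)C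
Why: Statistical silyl ether protection of a symmetric diol; with orcinol in excess the bulky chlorosilane should cap only one phenol, and the surplus diol is washed out with water.

Step 2
Reactants: 3 (E)-geranylacetone [(5E)-6,10-dimethylundeca-5,9-dien-2-one]
Product: 5 (4E)-4-methyl-8-oxonon-4-enal, via terminal epoxide 4 (not isolated)
Conditions: mCPBA (1.0 equiv), CH2Cl2, −20 °C; crude 4, H5IO6 (1.2 equiv), THF/H2O, 0 °C
Reagents that add atoms: 3-chloroperbenzoic acid (mCPBA), O=C(OO)c1cccc(Cl)c1
Why: Prilezhaev epoxidation should favour the more exposed terminal trisubstituted alkene, and periodic acid opens the epoxide to the diol and cleaves it (Malaprade-type glycol cleavage) without touching the ketone or the E alkene.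

Step 3
Reactants: 5 (4E)-4-methyl-8-oxonon-4-enal; 6 methyl 2-[bis(2,2,2-trifluoroethoxy)phosphoryl]propanoate
Product: 7 methyl (2Z,6E)-2,6-dimethyl-10-oxoundeca-2,6-dienoate
Conditions: KN(SiMe3)2, 18-crown-6, THF, −78 °C
Reagents that add atoms: none
Why: Still–Gennari olefination; the phosphonate anion attacks the aldehyde far faster than the methyl ketone, and the fast, kinetically controlled elimination of the trifluoroethyl phosphonate adduct should give the Z-configured 2-methyl enoate.

Step 4
Reactants: 7 methyl (2Z,6E)-2,6-dimethyl-10-oxoundeca-2,6-dienoate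
Product: 8 methyl (2Z,6E)-2,6-dimethyl-10-(trifluoromethylsulfonyloxy)undeca-2,6,10-trienoate
Conditions: KN(SiMe3)2 (1.05 equiv), THF, −78 °C; PhNTf2, −78 to 0 °C
Reagents that add atoms: N-phenylbis(trifluoromethanesulfonimide), O=S(=O)(N(c1ccccc1)S(=O)(=O)C(F)(F)F)C(F)(F)F
Why: Kinetic deprotonation at the ketone methyl group (more acidic than the enoate γ-positions) followed by O-sulfonylation gives the enol triflate; a minor internal regioisomer is harmless because both lead to the same cation in step 6.

Step 5
Reactants: 8 methyl (2Z,6E)-2,6-dimethyl-10-(trifluoromethylsulfonyloxy)undeca-2,6,10-trienoate; 2 3-methyl-5-(triisopropylsilyloxy)phenol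
Product: 9 methyl (2Z,6E)-2,6-dimethyl-10-[3-methyl-5-(triisopropylsilyloxy)phenoxy]undeca-2,6,10-trienoate
Conditions: Pd2(dba)3 (2 mol %), 2-di-tert-butylphosphino-2',4',6'-triisopropylbiphenyl (5 mol %), K3PO4, toluene, 80 °C
Reagents that add atoms: none
Why: Palladium-catalysed C–O cross-coupling of a vinyl triflate with a phenol (Buchwald–Hartwig-type etherification); the bulky electron-rich biaryl phosphine promotes C–O reductive elimination, and the mild phosphate base spares the methyl ester and the silyl ether.

Step 6
Reactants: 9 methyl (2Z,6E)-2,6-dimethyl-10-[3-methyl-5-(triisopropylsilyloxy)phenoxy]undeca-2,6,10-trienoate; 10 tert-butyldimethyl(vinyloxy)silane (2.5 equiv)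
Product: 12 methyl (2Z,6E)-9-[(2R)-4-(tert-butyldimethylsilyloxy)-2,5-dimethyl-7-(triisopropylsilyloxy)chroman-2-yl]-2,6-dimethylnona-2,6-dienoate (C4 epimers), via tertiary chloro ether 11 (not isolated)
Conditions: HCl (1.0 equiv, 2 M in Et2O), toluene, −78 °C; then BINOL-derived N-triflyl imidodiphosphorimidate acid bearing 3,3'-aryl groups (IDPi, 5 mol %), 10, −78 to −60 °C
Reagents that add atoms: hydrogen chloride, Cl (its chlorine stays only in 11)
Why: Proposed new method: Markovnikov addition of HCl converts the enol ether 9 into the dormant chloride 11, so that neither free acid nor a nucleophilic enol ether competes when 10 enters; the catalyst, silylated in situ by 10, then abstracts chloride as t-BuMe2SiCl and leaves the O-aryl oxocarbenium ion (O1=C2) paired with the confined chiral imidodiphosphorimidate anion. The CH2 terminus of 10 attacks C2 (C2–C3 bond), the O-silyl oxocarbenium carbon C4 so formed is captured by the tethered ortho carbon C4a of ring A (C4–C4a bond), and the proton lost on rearomatisation is consumed by a second equivalent of 10, which regenerates the silylated catalyst and gives acetaldehyde. The closest known reaction types are the racemic, Lewis-acid-promoted oxa-Povarov reaction of aldehyde-derived O-aryl oxocarbenium ions with alkenes and the confined-acid-catalysed enantioselective additions of enol silanes to aliphatic oxocarbenium ions and to methyl alkyl ketones; new are the ketone-derived O-aryl cation and the asymmetric course. Ring B closes in a formal [4+2] sense by a 6-exo-trig Friedel–Crafts attack of C4a on the C4=O+ bond. C2 is set in the C2–C3 bond formation by the chiral anion, whose pocket must tell the methyl group from the CH2CH2 chain (the catalyst antipode that leads to 2R has to be found by experiment), whereas C4 arises as an inconsequential epimer mixture that step 7 erases. The step needs closure at C4a instead of C8, secured by the para-directing O7 and by the bulky TIPS group that shields C8; arene attack instead of Prins capture by the C3'=C4' alkene, secured by the far more nucleophilic resorcinol-type ring and by the strained 4-exo or 5-endo geometry for attack on C2; and no re-ionisation of 12, secured by the bulky C4 silyl ether that the confined catalyst cannot reach.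

Step 7
Reactants: 12 methyl (2Z,6E)-9-[(2R)-4-(tert-butyldimethylsilyloxy)-2,5-dimethyl-7-(triisopropylsilyloxy)chroman-2-yl]-2,6-dimethylnona-2,6-dienoate
Product: 13 methyl (2Z,6E)-9-[(2R)-2,5-dimethyl-7-(triisopropylsilyloxy)chroman-2-yl]-2,6-dimethylnona-2,6-dienoate
Conditions: Et3SiH (3 equiv), Me3SiOTf (10 mol %), CH2Cl2, −78 to −40 °C
Reagents that add atoms: none
Why: Ionic hydrogenolysis of a benzylic silyl ether; the silyl triflate ionises C4–O to a cation stabilised by O1 (ortho) and O7 (para), which the silane should reduce faster than the alkenes can attack, and C2 is not involved, so its configuration is kept.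

Step 8
Reactants: 13 methyl (2Z,6E)-9-[(2R)-2,5-dimethyl-7-(triisopropylsilyloxy)chroman-2-yl]-2,6-dimethylnona-2,6-dienoate
Product: 14 methyl (2Z,6E)-9-[(2R)-7-hydroxy-2,5-dimethylchroman-2-yl]-2,6-dimethylnona-2,6-dienoate (target)
Conditions: Bu4NF (1.1 equiv), AcOH (1.1 equiv), THF, 0 °C
Reagents that add atoms: none
Why: Fluoride-induced cleavage of the aryl silyl ether; acetic acid buffers the phenoxide so that the methyl ester and the Z enoate stay untouched.

Compound list
1 | orcinol (5-methylbenzene-1,3-diol) | Cc1cc(O)cc(O)c1 | starting material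
2 | 3-methyl-5-(triisopropylsilyloxy)phenol | Cc1cc(O)cc(O[Si](C(C)C)(C(C)C)C(C)C)c1 | intermediate
3 | (E)-geranylacetone | CC(C)=CCC/C(C)=C/CCC(C)=O | starting material
4 | (5E)-8-(3,3-dimethyloxiran-2-yl)-6-methyloct-5-en-2-one (racemic epoxide) | CC1(C)OC1CC/C(C)=C/CCC(C)=O | intermediate
5 | (4E)-4-methyl-8-oxonon-4-enal | O=CCC/C(C)=C/CCC(C)=O | intermediate
6 | methyl 2-[bis(2,2,2-trifluoroethoxy)phosphoryl]propanoate | COC(=O)C(C)P(=O)(OCC(F)(F)F)OCC(F)(F)F | starting material
7 | methyl (2Z,6E)-2,6-dimethyl-10-oxoundeca-2,6-dienoate | COC(=O)/C(C)=C\CC/C(C)=C/CCC(C)=O | intermediate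
8 | methyl (2Z,6E)-2,6-dimethyl-10-(trifluoromethylsulfonyloxy)undeca-2,6,10-trienoate | COC(=O)/C(C)=C\CC/C(C)=C/CCC(=C)OS(=O)(=O)C(F)(F)F | intermediate
9 | methyl (2Z,6E)-2,6-dimethyl-10-[3-methyl-5-(triisopropylsilyloxy)phenoxy]undeca-2,6,10-trienoate | COC(=O)/C(C)=C\CC/C(C)=C/CCC(=C)Oc1cc(C)cc(O[Si](C(C)C)(C(C)C)C(C)C)c1 | intermediate
10 | tert-butyldimethyl(vinyloxy)silane | C=CO[Si](C)(C)C(C)(C)C | starting material
11 | methyl (2Z,6E)-10-chloro-2,6-dimethyl-10-[3-methyl-5-(triisopropylsilyloxy)phenoxy]undeca-2,6-dienoate (racemic) | COC(=O)/C(C)=C\CC/C(C)=C/CCC(C)(Cl)Oc1cc(C)cc(O[Si](C(C)C)(C(C)C)C(C)C)c1 | intermediate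
12 | methyl (2Z,6E)-9-[(2R)-4-(tert-butyldimethylsilyloxy)-2,5-dimethyl-7-(triisopropylsilyloxy)chroman-2-yl]-2,6-dimethylnona-2,6-dienoate (C4 epimers) | COC(=O)/C(C)=C\CC/C(C)=C/CC[C@]1(C)CC(O[Si](C)(C)C(C)(C)C)c2c(C)cc(O[Si](C(C)C)(C(C)C)C(C)C)cc2O1 | intermediate
13 | methyl (2Z,6E)-9-[(2R)-2,5-dimethyl-7-(triisopropylsilyloxy)chroman-2-yl]-2,6-dimethylnona-2,6-dienoate | COC(=O)/C(C)=C\CC/C(C)=C/CC[C@]1(C)CCc2c(C)cc(O[Si](C(C)C)(C(C)C)C(C)C)cc2O1 | intermediate
14 | methyl (2Z,6E)-9-[(2R)-7-hydroxy-2,5-dimethylchroman-2-yl]-2,6-dimethylnona-2,6-dienoate | COC(=O)/C(C)=C\CC/C(C)=C/CC[C@]1(C)CCc2c(C)cc(O)cc2O1 | target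

Total step count: 8. Longest linear sequence: 7 steps (3 to 14, steps 2–8).

Steps most likely to fail

Step 6. The ion pair may discriminate the two faces of C2 poorly. Uncatalysed ionisation of the chloride may feed a racemic background reaction. Loss of HCl may also return the enol ether, which then condenses with the cation. The fallback uses known chemistry, sets out from 7 and comes back at 14. Kabbe condensation of 7 with commercial 1-(2,4-dihydroxy-6-methylphenyl)ethanone F1 (pyrrolidine, toluene, reflux, water separator) should give the racemic chroman-4-one F2 by aldol condensation and oxa-Michael closure. NaBH4 in MeOH reduces it to the chroman-4-ol F3. Et3SiH/CF3CO2H in CH2Cl2 at −20 °C removes the benzylic hydroxyl to give the racemic chromane F4. Preparative chromatography on a polysaccharide-based chiral stationary phase then delivers the 2R enantiomer 14.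

Step 5. C–O reductive elimination may be slow. This would leave time for base-induced loss of triflic acid from the acyclic vinyl triflate or for its hydrolysis back to the ketone. The fallback sets out from 8 and comes back at 9. Miyaura borylation of 8 (B2pin2, PdCl2(dppf), KOAc, dioxane, 80 °C) gives the alkenyl pinacol boronate F5. This is joined to phenol 2 by an oxidative Chan–Lam coupling (Cu(OAc)2, pyridine, 4 Å molecular sieves, air, CH2Cl2, rt) to give 9.

Step 2. The peracid may distinguish the two trisubstituted alkenes poorly, so that internal epoxidation and double epoxidation erode the material. The fallback sets out from 3 and comes back at 4. Bromohydrin formation with N-bromosuccinimide in THF/H2O at 0 °C draws its terminal selectivity from the coiled chain in the aqueous medium and gives the bromohydrin F6. K2CO3 in MeOH closes it to the epoxide 4, which enters the periodic acid cleavage as before.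

Further compounds
F1 | step 6 | 1-(2,4-dihydroxy-6-methylphenyl)ethanone (commercial) | CC(=O)c1c(C)cc(O)cc1O
F2 | step 6 | racemic chroman-4-one, methyl (2Z,6E)-9-(7-hydroxy-2,5-dimethyl-4-oxochroman-2-yl)-2,6-dimethylnona-2,6-dienoate | COC(=O)/C(C)=C\CC/C(C)=C/CCC1(C)CC(=O)c2c(C)cc(O)cc2O1
F3 | step 6 | chroman-4-ol, methyl (2Z,6E)-9-(4,7-dihydroxy-2,5-dimethylchroman-2-yl)-2,6-dimethylnona-2,6-dienoate (racemic, C4 epimers) | COC(=O)/C(C)=C\CC/C(C)=C/CCC1(C)CC(O)c2c(C)cc(O)cc2O1
F4 | step 6 | racemic chromane, methyl (2Z,6E)-9-(7-hydroxy-2,5-dimethylchroman-2-yl)-2,6-dimethylnona-2,6-dienoate | COC(=O)/C(C)=C\CC/C(C)=C/CCC1(C)CCc2c(C)cc(O)cc2O1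
F5 | step 5 | alkenyl pinacol boronate, methyl (2Z,6E)-2,6-dimethyl-10-(4,4,5,5-tetramethyl-1,3,2-dioxaborolan-2-yl)undeca-2,6,10-trienoate | COC(=O)/C(C)=C\CC/C(C)=C/CCC(=C)B1OC(C)(C)C(C)(C)O1
F6 | step 2 | bromohydrin, (5E)-9-bromo-10-hydroxy-6,10-dimethylundec-5-en-2-one (racemic) | CC(C)(O)C(Br)CC/C(C)=C/CCC(C)=O
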